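**Retrosynthetic overview**

- Feature: in the lactone (O1, C2=O, C3, C4, C5) the two identical guaiacylmethyl arms on C3 and C4 are cis, so their benzylic carbons C7 (on C3) and C7' (on C4) can be tied by one sulfur atom into a thiolane cis-fused across C3–C4, and the sulfur excised afterwards.
- Target 23 ⇐ acetate methanolysis ⇐ C5 acetal to CH2 (hydrolysis, NaBH4, relactonisation) ⇐ Raney Ni removal of sulfur and O-benzyl ⇐ thieno[3,4-c]furanone 18.
- 18 ⇐ [3+2] cycloaddition forming C3–C7 and C4–C7': a 1,3-diaryl thiocarbonyl ylide, released from bis(alpha-silylbenzyl) sulfoxide 16, adds to C3=C4 of (5S)-3-acetoxy-5-(d-menthyloxy)butenolide 8, anti to the menthyloxy group.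
- 8 ⇐ furfural and (+)-menthol (photo-oxygenation, acetalisation, dihydroxylation, acetylation–elimination); 16 ⇐ O-benzylvanillin (Cu-catalysed silyl addition, chloride, thioacetate, thiolate alkylation to the symmetrical sulfide, S-oxidation), with PhMe2Si as the silyl group.
- Ring order: butenolide (from the furan) → temporary thiolane (step 10) → gamma-lactone reclosed after reduction of C5 (step 13).

Key step: step 10

Assumption: the target is the (3S,4R) cis-dibenzyl lactone as drawn; "d-menthyl" means (1S,2R,5S)-2-isopropyl-5-methylcyclohexyl; the lactone locants O1, C2, C3, C4, C5, C7 (benzylic on C3) and C7' (benzylic on C4) are kept for all intermediates; O-benzylvanillin and PhMe2Si–Bpin are purchased.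

**Route**

Step 1
Reactants: 1 furfural
Product: 3 5-hydroxyfuran-2(5H)-one (racemic), via furfural endoperoxide 2 (not isolated)
Conditions: O2, methylene blue (cat.), visible light, MeOH, rt
Reagents that add atoms: oxygen, O=O
Why: Singlet-oxygen [4+2] cycloaddition to the furan gives endoperoxide 2, which methanol fragments with loss of the formyl carbon as methyl formate to leave the gamma-hydroxybutenolide, and C5 needs no control here because it is equilibrated in step 2.

Step 2
Reactants: 3 5-hydroxyfuran-2(5H)-one; 4 (+)-menthol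
Product: 5 (5S)-5-{[(1S,2R,5S)-2-isopropyl-5-methylcyclohexyl]oxy}furan-2(5H)-one
Conditions: 4 (1.05 equiv), camphorsulfonic acid (cat.), toluene, reflux, Dean–Stark; crystallisation from petroleum ether, mother liquor re-equilibrated with acid
Reagents that add atoms: none
Why: Acid-catalysed acetalisation of the pseudo-acid gives both C5 epimers, which interconvert under the acid, and the (5S) epimer (mirror image of the crystalline acetal of the l-menthol series) should crystallise, so C5 is set by crystallisation-induced diastereomer enrichment.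

Step 3
Reactants: 5 (5S)-5-(d-menthyloxy)furan-2(5H)-one
Product: 6 (3R,4S,5S)-3,4-dihydroxy-5-(d-menthyloxy)dihydrofuran-2(3H)-one
Conditions: OsO4 (cat.), NMO (1.5 equiv), acetone/H2O, rt
Reagents that add atoms: N-methylmorpholine N-oxide, C[N+]1([O-])CCOCC1; water, O
Why: Catalytic syn-dihydroxylation of the butenolide alkene should occur anti to the menthyloxy group, and the configuration of the two new carbinol centres is immaterial because both become trigonal in step 4.

Step 4
Reactants: 6 (3R,4S,5S)-3,4-dihydroxy-5-(d-menthyloxy)dihydrofuran-2(3H)-one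
Product: 8 (5S)-5-(d-menthyloxy)-2-oxo-2,5-dihydrofuran-3-yl acetate, via diacetate 7 (not isolated)
Conditions: Ac2O (2.5 equiv), pyridine, DMAP (cat.), CH2Cl2, 0 °C to rt; then Et3N (1.5 equiv), 0 °C
Reagents that add atoms: acetic anhydride, CC(=O)OC(C)=O
Why: Acetylation followed by E1cB elimination of the C4 acetate (deprotonation at C3, alpha to the lactone carbonyl) is the standard passage from 2,3-di-O-acyl aldonolactones to 2-acyloxybutenolides, and the mild amine base at low temperature should leave the C5 acetal centre untouched.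

Step 5
Reactants: 9 4-(benzyloxy)-3-methoxybenzaldehyde
Product: 11 (±)-[4-(benzyloxy)-3-methoxyphenyl][dimethyl(phenyl)silyl]methanol, via O-boryl silyl carbinol 10 (not isolated)
Conditions: PhMe2Si–Bpin (1.2 equiv), (IPr)CuCl (5 mol %), NaOt-Bu (5 mol %), THF, rt; aq. NH4Cl work-up [IPr = 1,3-bis(2,6-diisopropylphenyl)imidazol-2-ylidene]
Reagents that add atoms: (dimethylphenylsilyl)boronic acid pinacol ester, CC1(C)OB(OC1(C)C)[Si](C)(C)c1ccccc1
Why: Copper-catalysed 1,2-addition of a silyl nucleophile (a monovalent copper silyl formed by Si–B transmetalation) to an aryl aldehyde gives the O-borylated alpha-silyl carbinol, which is hydrolysed on work-up, and the electron-rich arene disfavours a [1,2]-Brook shift while no stereocontrol is wanted.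

Step 6
Reactants: 11 (±)-[4-(benzyloxy)-3-methoxyphenyl][dimethyl(phenyl)silyl]methanol
Product: 12 (±)-{[4-(benzyloxy)-3-methoxyphenyl](chloro)methyl}dimethyl(phenyl)silane
Conditions: SOCl2 (1.2 equiv), CH2Cl2, 0 °C; volatiles removed under vacuum; crude chloride divided into two equal portions (one for step 7, one kept as a dry CH2Cl2 solution at −20 °C under N2 for step 8)
Reagents that add atoms: thionyl chloride, O=S(Cl)Cl
Why: Deoxychlorination of the electron-rich benzylic alpha-silyl carbinol through its chlorosulfite should be fast at 0 °C, the moisture-sensitive chloride is used crude, and no stereocontrol is needed.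

Step 7
Reactants: 12 (±)-{[4-(benzyloxy)-3-methoxyphenyl](chloro)methyl}dimethyl(phenyl)silane (first portion)
Product: 13 (±)-S-{[4-(benzyloxy)-3-methoxyphenyl][dimethyl(phenyl)silyl]methyl} ethanethioate
Conditions: KSAc (CH3COSK, 1.2 equiv), DMF, N2, 0 °C to rt
Reagents that add atoms: potassium thioacetate, CC(=O)[S-].[K+]
Why: SN2 displacement of the activated alpha-silyl benzylic chloride by the soft thioacetate anion installs one protected sulfur per benzylic carbon and cannot over-alkylate, because the thioester sulfur is no longer nucleophilic.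

Step 8
Reactants: 13 (±)-S-{[4-(benzyloxy)-3-methoxyphenyl][dimethyl(phenyl)silyl]methyl} ethanethioate; 12 (±)-{[4-(benzyloxy)-3-methoxyphenyl](chloro)methyl}dimethyl(phenyl)silane (second portion)
Product: 15 bis{[4-(benzyloxy)-3-methoxyphenyl][dimethyl(phenyl)silyl]methyl} sulfide (meso/dl mixture), via sodium alpha-silylbenzyl thiolate 14 (not isolated)
Conditions: 13 (1.0 equiv), NaOMe (1.0 equiv, 25 wt % in MeOH), degassed THF, 0 °C, 30 min; then 12 (1.0 equiv) in THF, 0 °C to rt
Reagents that add atoms: none
Why: Methoxide S-deacylates the thioester to thiolate 14, which is alkylated by chloride 12 in a thiolate SN2 thioether synthesis that should outpace methanolysis in the nearly aprotic medium, and the stereoisomer mixture is of no consequence because both benzylic centres become trigonal in the ylide.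

Step 9
Reactants: 15 bis{[4-(benzyloxy)-3-methoxyphenyl][dimethyl(phenyl)silyl]methyl} sulfide
Product: 16 bis{[4-(benzyloxy)-3-methoxyphenyl][dimethyl(phenyl)silyl]methyl} sulfoxide (stereoisomer mixture)
Conditions: mCPBA (1.0 equiv), CH2Cl2, −78 to −30 °C; cold aq. NaHCO3/Na2SO3 work-up, solution kept below 0 °C and used at once
Reagents that add atoms: 3-chloroperbenzoic acid, OOC(=O)c1cccc(Cl)c1
Why: Electrophilic S-oxidation by one equivalent of peracid at low temperature stops at the sulfoxide and is much faster than attack on the arenes, and cold handling forestalls a premature sila-Pummerer rearrangement.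

Step 10
Reactants: 8 (5S)-5-(d-menthyloxy)-2-oxo-2,5-dihydrofuran-3-yl acetate; 16 bis(alpha-silylbenzyl) sulfoxide
Product: 18 (3S,3aS,6aS)-4,6-bis[4-(benzyloxy)-3-methoxyphenyl]-3-(d-menthyloxy)-1-oxotetrahydro-1H-thieno[3,4-c]furan-6a(6H)-yl acetate (benzylic centres unassigned), via 1,3-diaryl thiocarbonyl ylide 17 (not isolated)
Conditions: 8 (1.0 equiv, about 1 M in DMPU), 16 (2.0 equiv) added slowly, 60–90 °C
Reagents that add atoms: none
Why: Warming the alpha-silyl sulfoxide should trigger a sila-Pummerer shift of one silyl group from carbon to the sulfoxide oxygen, after which the siloxide removes the second silyl group, releasing the disiloxane and ylide 17, a nucleophilic four-electron dipole that adds to the electron-poor C3=C4 bond of 8. The closest known reaction type is the [3+2] cycloaddition of thiocarbonyl ylides generated from bis(silylmethyl) sulfoxides to 5-alkoxybutenolides, applied here to an aryl-stabilised ylide and a 3-acyloxy dipolarophile. The thiolane is closed intermolecularly in one concerted suprafacial six-electron event that forms C3–C7 and C4–C7' together, so it is necessarily cis-fused to the lactone. C3 and C4 are set by approach of the ylide to the face anti to the C5 menthyloxy group, which puts the acetoxy group and H4 cis to each other and both benzylic carbons on the opposite face, while C7 and C7' follow the ylide geometry and are left uncontrolled because both are erased in step 11. The step needs facial selectivity, secured by the menthyloxy acetal, and a bimolecular addition that outruns conrotatory closure of the ylide to a thiirane and ylide dimerisation, secured by keeping the dipolarophile concentrated while the sulfoxide is fed in slowly; a 1,4-hydrogen shift of the ylide is excluded because its termini carry aryl groups.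

Step 11
Reactants: 18 cycloadduct
Product: 19 (3S,4S,5S)-3,4-bis(4-hydroxy-3-methoxybenzyl)-5-(d-menthyloxy)-2-oxotetrahydrofuran-3-yl acetate
Conditions: Raney Ni (W-2, washed neutral, excess), H2 (1 atm), EtOH/THF, reflux
Reagents that add atoms: none
Why: Raney Ni hydrogenolysis cleaves both benzylic C–S bonds and the aryl benzyl ethers, turning C7 and C7' into CH2 groups that stay cis on the lactone, while C3, C4 and C5, the acetal and the tertiary acetate are not affected by these neutral reductive conditions.

Step 12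
Reactants: 19 desulfurised acetal
Product: 20 (3S,4S)-5-hydroxy-3,4-bis(4-hydroxy-3-methoxybenzyl)-2-oxotetrahydrofuran-3-yl acetate (C5 epimers)
Conditions: 1 M HCl, dioxane/H2O (1:1), 60 °C
Reagents that add atoms: water, O
Why: Acid-catalysed hydrolysis of the acyloxy-alkoxy acetal releases (+)-menthol and the 5-hydroxy lactone (ring tautomer of the aldehyde acid), the water-rich medium traps the oxocarbenium ion, and C4 should survive because acid-catalysed enolisation of the minor open-chain aldehyde is slow.

Step 13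
Reactants: 20 lactol
Product: 22 (3S,4R)-3,4-bis(4-hydroxy-3-methoxybenzyl)-2-oxotetrahydrofuran-3-yl acetate, via hydroxy acid 21 (not isolated)
Conditions: NaBH4 (4 equiv), EtOH/H2O, 0 °C; then 2 M HCl to pH 1, rt
Reagents that add atoms: none
Why: Borohydride reduces the aldehyde of the ring-opened lactol at mildly basic pH much faster than that aldehyde can enolise (so no C4 epimerisation and no beta-elimination of acetate), and the gamma-hydroxy acid 21 lactonises on acidification to the only ring available to it.

Step 14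
Reactants: 22 acetoxy lactone
Product: 23 (3S,4R)-3-hydroxy-3,4-bis(4-hydroxy-3-methoxybenzyl)dihydrofuran-2(3H)-one (target)
Conditions: K2CO3 (2.5 equiv), MeOH, N2, 0 °C to rt; then 1 M HCl to pH 2, rt
Reagents that add atoms: none
Why: Base-mediated transesterification removes the activated alpha-acyloxy acetate, neither stereocentre can epimerise (C3 is quaternary, C4 is not alpha to a carbonyl), and acidification recloses any lactone opened by methoxide, so material in which the acetyl group migrated or was lost during step 13 converges on the same product.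

**Compound list**

1 | furfural | O=Cc1ccco1 | starting material
2 | furfural endoperoxide (2,3,7-trioxabicyclo[2.2.1]hept-5-ene-1-carbaldehyde) | O=CC12C=CC(OO1)O2 | intermediate (not isolated)
3 | 5-hydroxyfuran-2(5H)-one (racemic) | O=C1C=CC(O)O1 | intermediate
4 | (+)-menthol, (1S,2R,5S)-2-isopropyl-5-methylcyclohexanol | CC(C)[C@H]1CC[C@H](C)C[C@@H]1O | starting material
5 | (5S)-5-{[(1S,2R,5S)-2-isopropyl-5-methylcyclohexyl]oxy}furan-2(5H)-one | O=C1C=C[C@@H](O[C@H]2C[C@@H](C)CC[C@@H]2C(C)C)O1 | intermediate
6 | (3R,4S,5S)-3,4-dihydroxy-5-(d-menthyloxy)dihydrofuran-2(3H)-one | O=C1O[C@H](O[C@H]2C[C@@H](C)CC[C@@H]2C(C)C)[C@@H](O)[C@H]1O | intermediate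
7 | (3R,4S,5S)-5-(d-menthyloxy)-2-oxotetrahydrofuran-3,4-diyl diacetate | O=C1O[C@H](O[C@H]2C[C@@H](C)CC[C@@H]2C(C)C)[C@@H](OC(C)=O)[C@H]1OC(C)=O | intermediate (not isolated)
8 | (5S)-5-(d-menthyloxy)-2-oxo-2,5-dihydrofuran-3-yl acetate | CC(=O)OC1=C[C@@H](O[C@H]2C[C@@H](C)CC[C@@H]2C(C)C)OC1=O | intermediate
9 | 4-(benzyloxy)-3-methoxybenzaldehyde (O-benzylvanillin) | COc1cc(C=O)ccc1OCc1ccccc1 | starting material
10 | 2-{[4-(benzyloxy)-3-methoxyphenyl][dimethyl(phenyl)silyl]methoxy}-4,4,5,5-tetramethyl-1,3,2-dioxaborolane (racemic) | COc1cc(C(OB2OC(C)(C)C(C)(C)O2)[Si](C)(C)c2ccccc2)ccc1OCc1ccccc1 | intermediate (not isolated)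
11 | (±)-[4-(benzyloxy)-3-methoxyphenyl][dimethyl(phenyl)silyl]methanol | COc1cc(C(O)[Si](C)(C)c2ccccc2)ccc1OCc1ccccc1 | intermediate
12 | (±)-{[4-(benzyloxy)-3-methoxyphenyl](chloro)methyl}dimethyl(phenyl)silane | COc1cc(C(Cl)[Si](C)(C)c2ccccc2)ccc1OCc1ccccc1 | intermediate
13 | (±)-S-{[4-(benzyloxy)-3-methoxyphenyl][dimethyl(phenyl)silyl]methyl} ethanethioate | COc1cc(C(SC(C)=O)[Si](C)(C)c2ccccc2)ccc1OCc1ccccc1 | intermediate
14 | sodium [4-(benzyloxy)-3-methoxyphenyl][dimethyl(phenyl)silyl]methanethiolate (racemic) | COc1cc(C([S-])[Si](C)(C)c2ccccc2)ccc1OCc1ccccc1.[Na+] | intermediate (not isolated)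
15 | bis{[4-(benzyloxy)-3-methoxyphenyl][dimethyl(phenyl)silyl]methyl} sulfide (meso/dl mixture) | COc1cc(C(SC(c2ccc(OCc3ccccc3)c(OC)c2)[Si](C)(C)c2ccccc2)[Si](C)(C)c2ccccc2)ccc1OCc1ccccc1 | intermediate
16 | bis{[4-(benzyloxy)-3-methoxyphenyl][dimethyl(phenyl)silyl]methyl} sulfoxide (stereoisomer mixture) | COc1cc(C(S(=O)C(c2ccc(OCc3ccccc3)c(OC)c2)[Si](C)(C)c2ccccc2)[Si](C)(C)c2ccccc2)ccc1OCc1ccccc1 | intermediate
17 | 1,3-bis[4-(benzyloxy)-3-methoxyphenyl] thiocarbonyl ylide | COc1cc(C=[S+][CH-]c2ccc(OCc3ccccc3)c(OC)c2)ccc1OCc1ccccc1 | intermediate (not isolated)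
18 | (3S,3aS,6aS)-4,6-bis[4-(benzyloxy)-3-methoxyphenyl]-3-(d-menthyloxy)-1-oxotetrahydro-1H-thieno[3,4-c]furan-6a(6H)-yl acetate; thiolane cis-fused, acetoxy, H-3a and menthyloxy on one face, C4 and C6 unassigned | CC(=O)O[C@]12C(=O)O[C@H](O[C@H]3C[C@@H](C)CC[C@@H]3C(C)C)[C@H]1C(c1ccc(OCc3ccccc3)c(OC)c1)SC2c1ccc(OCc2ccccc2)c(OC)c1 | intermediate
19 | (3S,4S,5S)-3,4-bis(4-hydroxy-3-methoxybenzyl)-5-(d-menthyloxy)-2-oxotetrahydrofuran-3-yl acetate | CC(=O)O[C@]1(Cc2ccc(O)c(OC)c2)C(=O)O[C@H](O[C@H]2C[C@@H](C)CC[C@@H]2C(C)C)[C@H]1Cc1ccc(O)c(OC)c1 | intermediate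
20 | (3S,4S)-5-hydroxy-3,4-bis(4-hydroxy-3-methoxybenzyl)-2-oxotetrahydrofuran-3-yl acetate (C5 epimers) | CC(=O)O[C@]1(Cc2ccc(O)c(OC)c2)C(=O)OC(O)[C@H]1Cc1ccc(O)c(OC)c1 | intermediate
21 | (2S,3R)-2-acetoxy-2-(4-hydroxy-3-methoxybenzyl)-3-(hydroxymethyl)-4-(4-hydroxy-3-methoxyphenyl)butanoic acid | CC(=O)O[C@](Cc1ccc(O)c(OC)c1)(C(=O)O)[C@@H](CO)Cc1ccc(O)c(OC)c1 | intermediate (not isolated)
22 | (3S,4R)-3,4-bis(4-hydroxy-3-methoxybenzyl)-2-oxotetrahydrofuran-3-yl acetate | CC(=O)O[C@]1(Cc2ccc(O)c(OC)c2)C(=O)OC[C@H]1Cc1ccc(O)c(OC)c1 | intermediate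
23 | (3S,4R)-3-hydroxy-3,4-bis(4-hydroxy-3-methoxybenzyl)dihydrofuran-2(3H)-one | COc1cc(C[C@@H]2COC(=O)[C@]2(O)Cc2ccc(O)c(OC)c2)ccc1O | target

**Step count**

Total: 14 steps. Longest linear sequence: 10 steps (steps 5–14, from O-benzylvanillin); the butenolide branch (steps 1–4) joins at step 10.

**Steps most likely to fail**

Step 10. The aryl-stabilised ylide may close to a thiirane or dimerise faster than it adds to the hindered trisubstituted alkene, or the addition may show poor facial selectivity. The fallback sets out from 5 and 9 and returns at 19; it builds the same C3/C4 relationship by conjugate addition, alkylation and enolate hydroxylation. Aldehyde 9 is thioacetalised (propane-1,3-dithiol, BF3·OEt2) to 2-[4-(benzyloxy)-3-methoxyphenyl]-1,3-dithiane F1. A second portion of 9 is reduced (NaBH4) to 4-(benzyloxy)-3-methoxybenzyl alcohol F2 and brominated (PBr3) to 4-(benzyloxy)-3-methoxybenzyl bromide F3. The lithium salt of F1 (n-BuLi, THF, −78 °C) adds 1,4 to butenolide 5 anti to the menthyloxy group, and the lactone enolate is alkylated in the same flask by F3, trans to the new C4 substituent, which should give (3S,4S,5S)-3-[4-(benzyloxy)-3-methoxybenzyl]-4-{2-[4-(benzyloxy)-3-methoxyphenyl]-1,3-dithian-2-yl}-5-(d-menthyloxy)dihydrofuran-2(3H)-one F4. Enolisation of F4 (KN(SiMe3)2, THF, −78 °C) and oxidation with 2-(phenylsulfonyl)-3-phenyloxaziridine on the face anti to the bulky C4 group should give the (3S,4S,5S)-3-hydroxy lactone F5, in which the C3 benzyl group is cis to the C4 substituent. Acetylation (Ac2O, DMAP, Et3N) gives the (3S,4S,5S) tertiary acetate F6, and Raney Ni (EtOH, reflux) then removes the dithiane sulfur and both benzyl ethers to give 19.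

Step 12. Hydrolysis of the hindered acetal may be slow, and prolonged heating in acid could then allow Friedel–Crafts capture of the C5 oxocarbenium ion by a guaiacyl ring or epimerisation at C4 through the enol of the open-chain aldehyde. The fallback sets out from 19 and returns at 23, without an acidic hydrolysis. Compound 19 is treated with excess NaBH4 in aqueous ethanolic NaOH (0 °C to rt): hydroxide opens the lactone and cleaves the acetate, and the aldehyde released from the hemiacetal is reduced as it forms, which should give (2S,3R)-2-hydroxy-2-(4-hydroxy-3-methoxybenzyl)-3-(hydroxymethyl)-4-(4-hydroxy-3-methoxyphenyl)butanoic acid F7 as its salt. Acidification to pH 1 closes the lactone and gives 23 directly.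

Step 8. The labile chloride may be solvolysed or lose HCl before the hindered thiolate attacks it, or the thiolate may be oxidised to the disulfide. The fallback sets out from 13 and 11 and returns at 15; it forms the second C–S bond by acid-catalysed dehydrative substitution, with no chloride and no basic nucleophile. Thioacetate 13 is cleaved (K2CO3, degassed MeOH, 0 °C; then dilute HCl) and the free [4-(benzyloxy)-3-methoxyphenyl][dimethyl(phenyl)silyl]methanethiol F8 is isolated under N2. ZnI2-catalysed dehydrative thioetherification of carbinol 11 with F8 (ClCH2CH2Cl, rt), which passes through the p-alkoxybenzylic cation of 11, should give sulfide 15.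

**Further compounds**

F1 | step 10 | 2-[4-(benzyloxy)-3-methoxyphenyl]-1,3-dithiane | COc1cc(C2SCCCS2)ccc1OCc1ccccc1
F2 | step 10 | 4-(benzyloxy)-3-methoxybenzyl alcohol | COc1cc(CO)ccc1OCc1ccccc1
F3 | step 10 | 4-(benzyloxy)-3-methoxybenzyl bromide | COc1cc(CBr)ccc1OCc1ccccc1
F4 | step 10 | (3S,4S,5S)-3-[4-(benzyloxy)-3-methoxybenzyl]-4-{2-[4-(benzyloxy)-3-methoxyphenyl]-1,3-dithian-2-yl}-5-(d-menthyloxy)dihydrofuran-2(3H)-one | O=C1O[C@H](O[C@H]2C[C@@H](C)CC[C@@H]2C(C)C)[C@@H](C2(c3ccc(OCc4ccccc4)c(OC)c3)SCCCS2)[C@@H]1Cc1ccc(OCc2ccccc2)c(OC)c1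
F5 | step 10 | (3S,4S,5S)-3-[4-(benzyloxy)-3-methoxybenzyl]-4-{2-[4-(benzyloxy)-3-methoxyphenyl]-1,3-dithian-2-yl}-3-hydroxy-5-(d-menthyloxy)dihydrofuran-2(3H)-one | O=C1O[C@H](O[C@H]2C[C@@H](C)CC[C@@H]2C(C)C)[C@@H](C2(c3ccc(OCc4ccccc4)c(OC)c3)SCCCS2)[C@@]1(O)Cc1ccc(OCc2ccccc2)c(OC)c1
F6 | step 10 | (3S,4S,5S)-3-[4-(benzyloxy)-3-methoxybenzyl]-4-{2-[4-(benzyloxy)-3-methoxyphenyl]-1,3-dithian-2-yl}-5-(d-menthyloxy)-2-oxotetrahydrofuran-3-yl acetate | O=C1O[C@H](O[C@H]2C[C@@H](C)CC[C@@H]2C(C)C)[C@@H](C2(c3ccc(OCc4ccccc4)c(OC)c3)SCCCS2)[C@@]1(OC(C)=O)Cc1ccc(OCc2ccccc2)c(OC)c1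
F7 | step 12 | (2S,3R)-2-hydroxy-2-(4-hydroxy-3-methoxybenzyl)-3-(hydroxymethyl)-4-(4-hydroxy-3-methoxyphenyl)butanoic acid | OC(=O)[C@](O)(Cc1ccc(O)c(OC)c1)[C@@H](CO)Cc1ccc(O)c(OC)c1
F8 | step 8 | [4-(benzyloxy)-3-methoxyphenyl][dimethyl(phenyl)silyl]methanethiol (racemic) | COc1cc(C(S)[Si](C)(C)c2ccccc2)ccc1OCc1ccccc1
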